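Rings: A and D are the outer 3-hydroxyphenyl rings, B is the 1,4-phenylene and C is the catechol ring, joined as A–CH2CH2–B–O–C–CH2CH2–D. The molecule is achiral, so no stereochemistry has to be set.
Enabling feature: in rings A and D the bridge is on C1 and the hydroxyl on C3, a 1,3 relation that an alkyl group cannot direct. C2 lies ortho to both, so a carboxyl placed there has C3–H as its only free ortho C–H and can later leave as CO2.
Retrosynthesis: unmask the ring C catechol from two methyl ethers, put a carboxyl back on C2 of rings A and D, and cut both C3–O bonds of rings A and D. Then cut the central CH2–CH2 bond of each bridge, and last the ring B–O bond.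
Forward: all four benzene rings are bought and none is built. B and C are joined by SNAr, and A and D are attached together by a twofold lateral alkylation. Both hydroxyls then enter together by C–H oxygenation, and CO2 and the methyl groups are removed last.

Key step: step 5

Assumption: the oxygen balance of step 5 is written as one O2 for the two C–H bonds, with both oxygen atoms ending up in phenol groups.

Step 1
Reactants: 1 3-hydroxy-4,5-dimethoxybenzaldehyde; 2 4-fluorobenzaldehyde
Product: 3 3-(4-formylphenoxy)-4,5-dimethoxybenzaldehyde
Conditions: K2CO3, DMF, 140 °C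
Reagents that add atoms: none
Why: Nucleophilic aromatic substitution (SNAr), in which the phenoxide of 1 adds para to the formyl group of 2, the Meisenheimer adduct is stabilised by that carbonyl and expels fluoride, and neither aldehyde is enolisable, so the base has nothing else to attack.

Step 2
Reactants: 3 3-(4-formylphenoxy)-4,5-dimethoxybenzaldehyde
Product: 4 {3-[4-(hydroxymethyl)phenoxy]-4,5-dimethoxyphenyl}methanol
Conditions: NaBH4, MeOH–THF, 0 °C → rt
Reagents that add atoms: none
Why: Hydride reduction of both aldehydes with NaBH4, which leaves the diaryl ether and the methyl ethers untouched.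

Step 3
Reactants: 4 {3-[4-(hydroxymethyl)phenoxy]-4,5-dimethoxyphenyl}methanol
Product: 5 5-(bromomethyl)-1-[4-(bromomethyl)phenoxy]-2,3-dimethoxybenzene
Conditions: PBr3, CH2Cl2, 0 °C
Reagents that add atoms: phosphorus tribromide, BrP(Br)Br
Why: Bromination of primary benzylic alcohols through phosphite esters and SN2 displacement by bromide, run cold with the product used at once because both bromides sit on oxygenated rings.

Step 4
Reactants: 6 2-methylbenzoic acid; 5 5-(bromomethyl)-1-[4-(bromomethyl)phenoxy]-2,3-dimethoxybenzene
Product: 8 2-[2-(4-{5-[2-(2-carboxyphenyl)ethyl]-2,3-dimethoxyphenoxy}phenyl)ethyl]benzoic acid (the bis(acid)), via dilithiated 2-methylbenzoic acid 7 (not isolated)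
Conditions: 6 (2.5 equiv), LiN(i-Pr)2 (commercial solution, 2.0 equiv per 6), THF, −78 → 0 °C; then 5, −78 °C → rt; aq HCl
Reagents that add atoms: lithium diisopropylamide, CC(C)N([Li])C(C)C (supplies the lithium of 7 only; nothing of it stays in 8)
Why: Lateral lithiation and alkylation, in which the amide base removes first the carboxyl proton and then a proton of the ortho methyl group, and the benzylic carbanion, held by the neighbouring lithium carboxylate, displaces both primary benzylic bromides of 5 by SN2 at carbon to form the two CH2–CH2 bridges at once.

Step 5
Reactants: 8 2-[2-(4-{5-[2-(2-carboxyphenyl)ethyl]-2,3-dimethoxyphenoxy}phenyl)ethyl]benzoic acid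
Product: 9 2-[2-(4-{5-[2-(2-carboxy-3-hydroxyphenyl)ethyl]-2,3-dimethoxyphenoxy}phenyl)ethyl]-6-hydroxybenzoic acid (the bis(6-alkylsalicylic acid))
Conditions: Pd(OAc)2 (10 mol % per CO2H), KOAc (2 equiv per CO2H), O2 (5 atm), DMA, 115 °C; then aq HCl
Reagents that add atoms: dioxygen, O=O
Why: Divalent palladium is captured by the potassium carboxylate on C2 and cleaves the neighbouring C3–H bond by acetate-assisted concerted metalation–deprotonation; the five-membered palladacycle takes up O2 at its aryl–palladium bond, and protonolysis liberates the phenol and regenerates divalent palladium without a co-oxidant. The reaction type is the known Pd(OAc)2-catalysed, carboxylate-directed ortho C–H hydroxylation of benzoic acids with O2, for which 2-alkylbenzoic acids such as 6 are typical substrates; here it runs at two independent sites of one molecule. No ring is closed and no stereocentre is created; the two C3–O bonds of rings A and D are the only bonds formed. Site selectivity is built into 8, since one ortho position of each carboxyl carries the bridge and C3–H is the only one left, while rings B and C have no coordinating group and face only the much slower undirected palladation. The selectivity that must be secured is aryl C–H over the benzylic C–H of the ortho bridge, which would end in lactone closure; the five-membered aryl palladacycle is favoured over the six-membered benzylic one, and leaving out one-electron oxidants such as Ag2CO3 or K2S2O8 shuts the radical path to benzylic oxidation. A second hydroxylation on the same ring is impossible because no ortho C–H remains, and any early loss of CO2 after hydroxylation only anticipates step 6.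

Step 6
Reactants: 9 2-[2-(4-{5-[2-(2-carboxy-3-hydroxyphenyl)ethyl]-2,3-dimethoxyphenoxy}phenyl)ethyl]-6-hydroxybenzoic acid
Product: 10 3-[2-(4-{5-[2-(3-hydroxyphenyl)ethyl]-2,3-dimethoxyphenoxy}phenyl)ethyl]phenol (perrottetin F with ring C as its dimethyl ether)
Conditions: Cu2O (cat.), 1,10-phenanthroline (cat.), NMP–quinoline 3:1, 170 °C, N2
Reagents that add atoms: none
Why: Copper-catalysed protodecarboxylation, in which the carboxylate bound to monovalent copper extrudes CO2, helped by the twist that the flanking hydroxyl and bridge impose on the carboxyl, and the aryl–copper species is protonated by further acid, in line with the ready thermal loss of CO2 from 6-alkylsalicylic acids.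

Step 7
Reactants: 10 3-[2-(4-{5-[2-(3-hydroxyphenyl)ethyl]-2,3-dimethoxyphenoxy}phenyl)ethyl]phenol
Product: 11 perrottetin F, 3-{4-[2-(3-hydroxyphenyl)ethyl]phenoxy}-5-[2-(3-hydroxyphenyl)ethyl]benzene-1,2-diol
Conditions: BBr3 (6 equiv), CH2Cl2, −78 °C → rt; then H2O
Reagents that add atoms: none
Why: Lewis acid cleavage of aryl methyl ethers, in which BBr3 binds each methoxy oxygen and bromide removes the methyl group by SN2, while the diaryl ether offers no sp3 carbon and stays intact, and hydrolysis of the borate esters frees the catechol.

Compound list
1 | 3-hydroxy-4,5-dimethoxybenzaldehyde | COc1cc(C=O)cc(O)c1OC | starting material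
2 | 4-fluorobenzaldehyde | O=Cc1ccc(F)cc1 | starting material
3 | 3-(4-formylphenoxy)-4,5-dimethoxybenzaldehyde | O=Cc1ccc(Oc2cc(C=O)cc(OC)c2OC)cc1 | intermediate
4 | {3-[4-(hydroxymethyl)phenoxy]-4,5-dimethoxyphenyl}methanol | OCc1ccc(Oc2cc(CO)cc(OC)c2OC)cc1 | intermediate
5 | 5-(bromomethyl)-1-[4-(bromomethyl)phenoxy]-2,3-dimethoxybenzene | BrCc1ccc(Oc2cc(CBr)cc(OC)c2OC)cc1 | intermediate
6 | 2-methylbenzoic acid | Cc1ccccc1C(=O)O | starting material
7 | dilithiated 2-methylbenzoic acid (not isolated) | [Li]Cc1ccccc1C(=O)O[Li] | intermediate
8 | 2-[2-(4-{5-[2-(2-carboxyphenyl)ethyl]-2,3-dimethoxyphenoxy}phenyl)ethyl]benzoic acid | OC(=O)c1ccccc1CCc1ccc(Oc2cc(CCc3ccccc3C(=O)O)cc(OC)c2OC)cc1 | intermediate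
9 | 2-[2-(4-{5-[2-(2-carboxy-3-hydroxyphenyl)ethyl]-2,3-dimethoxyphenoxy}phenyl)ethyl]-6-hydroxybenzoic acid | OC(=O)c1c(O)cccc1CCc1ccc(Oc2cc(CCc3cccc(O)c3C(=O)O)cc(OC)c2OC)cc1 | intermediate
10 | 3-[2-(4-{5-[2-(3-hydroxyphenyl)ethyl]-2,3-dimethoxyphenoxy}phenyl)ethyl]phenol | Oc1cccc(CCc2ccc(Oc3cc(CCc4cccc(O)c4)cc(OC)c3OC)cc2)c1 | intermediate
11 | perrottetin F | Oc1cccc(CCc2ccc(Oc3cc(CCc4cccc(O)c4)cc(O)c3O)cc2)c1 | target

Total step count: 7.
Longest linear sequence: 7 steps (1 → 3 → 4 → 5 → 8 → 9 → 10 → 11). Compounds 2 and 6 are bought and enter in steps 1 and 4.

Steps most likely to fail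

**Step 5.**
- Palladation or autoxidation may occur at the benzylic C–H of the bridge, followed by lactone closure, or the bridge may be dehydrogenated.
- The reaction may stall after the first hydroxylation, because the salicylate already formed chelates palladium.
- CO2 may be lost before hydroxylation, which removes the director.
- Fallback (sets out from 5, comes back at 11): the C3 oxygen is bought instead of made.
- Commercial 2-methoxy-6-methylbenzoic acid (COc1cccc(C)c1C(=O)O) is deprotonated twice with LiN(i-Pr)2 in THF to dilithiated 2-methoxy-6-methylbenzoic acid F1.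
- This is alkylated with dibromide 5 in the manner of step 4 to give the bis(2-methoxy-6-alkylbenzoic acid) F2.
- Its carboxyl groups are again flanked on both sides, so the Cu2O and 1,10-phenanthroline conditions of step 6 should lead to perrottetin F tetramethyl ether F3.
- BBr3 in CH2Cl2 then removes all four methyl groups to give 11.

**Step 4.**
- Halogen–lithium exchange or single-electron transfer between the benzylic organolithium and the benzylic bromides may cause Wurtz-type homocoupling.
- Proton transfer from the first-formed product to unreacted 7 may lead to a second alkylation at the same carbon.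
- Reaction may be incomplete at one of the two sites.
- Left-over 6 must be removed fully, since it would compete for palladium in step 5.
- Fallback (sets out from 3, with 7 generated as in step 4, comes back at 8, and makes steps 2 and 3 unnecessary): the electrophile is changed from bromide to aldehyde.
- Addition of 7 to both formyl groups of 3 at −78 °C and acidification with aq HCl should give, by spontaneous lactonisation, the bis(3-aryl-3,4-dihydroisocoumarin) F4 as a mixture of diastereomers.
- Hydrogenolysis of its two benzylic C–O bonds (H2, Pd/C, AcOH–EtOAc) erases both stereocentres and gives 8.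

**Step 6.**
- Loss of CO2 may be incomplete at one of the two sites, because salicylate chelation ties up the copper.
- Copper-mediated oxidative coupling of the free phenols may occur if air enters.
- Fallback (sets out from 9, comes back at 11, merging steps 6 and 7): the organocopper pathway is given up for Brønsted acid ipso-protonation.
- Heating 9 in molten pyridinium chloride at about 190 °C under N2 should protonate the carboxyl-bearing C2, which is activated by the ortho hydroxyl, and expel CO2.
- In the same melt, chloride removes the two methyl groups of ring C by SN2. The diaryl ether and the bridges tolerate these conditions.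
- New compounds on this way: none F0.

Further compounds
F1 | step 5 | dilithiated 2-methoxy-6-methylbenzoic acid | [Li]Cc1cccc(OC)c1C(=O)O[Li]
F2 | step 5 | bis(2-methoxy-6-alkylbenzoic acid), 2-[2-(4-{5-[2-(2-carboxy-3-methoxyphenyl)ethyl]-2,3-dimethoxyphenoxy}phenyl)ethyl]-6-methoxybenzoic acid | COc1cccc(CCc2ccc(Oc3cc(CCc4cccc(OC)c4C(=O)O)cc(OC)c3OC)cc2)c1C(=O)O
F3 | step 5 | perrottetin F tetramethyl ether | COc1cccc(CCc2ccc(Oc3cc(CCc4cccc(OC)c4)cc(OC)c3OC)cc2)c1
F4 | step 4 | bis(3-aryl-3,4-dihydroisocoumarin), mixture of diastereomers | O=C1OC(Cc2ccccc12)c1ccc(Oc2cc(C3Cc4ccccc4C(=O)O3)cc(OC)c2OC)cc1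
F0 | step 6 | none | none
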